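## Retrosynthetic overview

1. Target 24 ⇐ sodium tetronate 23 (the acidic work-up also unmasks the furyl ketone) ⇐ C2–C3 bond by a carbonate-Claisen ring closure ⇐ temporary bis(alkylidene)-1,3-dioxolan-2-one 22 ⇐ gold-catalysed 5-exo-dig closure of the (E)-enol tert-butyl carbonate 21.
2. Enabling feature: the 2-(carbonyloxy)-1-en-3-yne of 21. Its carbonate C=O oxygen lies five atoms from the proximal alkyne carbon (future ring C4). The dioxolanone ring so formed, with a C2–O4 bond absent from the target, delivers oxygen to C4, holds the future lactone carbonyl C2 on O1, and turns the alkyne into the enolate whose carbon (future C3) then takes C2; the temporary ring is cleaved in that event.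
3. 21 ⇐ kinetic E(O)-enolisation and O-acylation of propynyl ketone 19, which sets the (E)-alkylidene; 19 ⇐ Weinreb amide 17 + propynyl Grignard; the methyl stereocentre ⇐ Cu/Josiphos conjugate addition of MeMgBr to enethioate 15.
4. Chain ⇐ geranyl acetate: SeO2 oxidation at C8, Cu-catalysed coupling with an acetal Grignard, and dithiane (acyl-anion) alkylation at C1; the ketone is carried as dithiane, then as dimethyl ketal.
5. Ring order: furan (bought) → dithiane (step 6, temporary) → dioxolanone (step 15, temporary) → butenolide (step 15, last).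

Key step: step 15

Remark: ring locants O1, C2–C5 are those of the furan-2(5H)-one (C3 methyl, C4 hydroxyl, C5 alkylidene), and O4 is the oxygen on C4; the given SMILES is read as (5E) with an (S) methyl centre.
Remark: the sense of induction in step 10 is assigned by analogy; the Josiphos enantiomer that gives (3S)-16 is the one to use.

## Route

Step 1
Reactants: 1 geranyl acetate
Product: 2 (2E,6E)-8-hydroxy-3,7-dimethylocta-2,6-dien-1-yl acetate
Conditions: SeO2 (0.2 eq), t-BuOOH, salicylic acid (cat.), CH2Cl2, rt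
Reagents that add atoms: tert-butyl hydroperoxide, CC(C)(C)OO
Why: Riley-type SeO2 allylic oxidation (ene reaction, then [2,3]-shift) should hydroxylate the (E)-methyl of the electron-rich terminal alkene and leave the acetate-deactivated 2,3-alkene alone.

Step 2
Reactants: 2 (2E,6E)-8-hydroxy-3,7-dimethylocta-2,6-dien-1-yl acetate
Product: 3 (2E,6E)-8-bromo-3,7-dimethylocta-2,6-dien-1-yl acetate
Conditions: CBr4, PPh3, CH2Cl2, 0 °C
Reagents that add atoms: tetrabromomethane, BrC(Br)(Br)Br
Why: The Appel reaction should convert the primary allylic alcohol into the bromide under neutral conditions without allylic transposition or loss of the acetate.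

Step 3
Reactants: 3 (2E,6E)-8-bromo-3,7-dimethylocta-2,6-dien-1-yl acetate; 4 [2-(1,3-dioxolan-2-yl)ethyl]magnesium bromide
Product: 5 (2E,6E)-10-(1,3-dioxolan-2-yl)-3,7-dimethyldeca-2,6-dien-1-yl acetate
Conditions: Li2CuCl4 (3 mol%), THF, slow addition of 4, −78 → −20 °C
Reagents that add atoms: none
Why: In the Li2CuCl4-catalysed Grignard cross-coupling the primary allylic bromide should react at its α-carbon with retention of the (E)-alkene, and much faster than the allylic acetate or its carbonyl group at this temperature.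

Step 4
Reactants: 5 (2E,6E)-10-(1,3-dioxolan-2-yl)-3,7-dimethyldeca-2,6-dien-1-yl acetate
Product: 6 (2E,6E)-10-(1,3-dioxolan-2-yl)-3,7-dimethyldeca-2,6-dien-1-ol
Conditions: K2CO3 (0.3 eq), MeOH, rt
Reagents that add atoms: none
Why: Base-catalysed transesterification (methanolysis) should remove the acetate while the acetal, inert to base, stays.

Step 5
Reactants: 6 (2E,6E)-10-(1,3-dioxolan-2-yl)-3,7-dimethyldeca-2,6-dien-1-ol
Product: 7 2-[(4E,8E)-10-bromo-4,8-dimethyldeca-4,8-dien-1-yl]-1,3-dioxolane
Conditions: CBr4, PPh3, CH2Cl2, −20 → 0 °C; used crude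
Reagents that add atoms: tetrabromomethane, BrC(Br)(Br)Br
Why: The Appel reaction should give the geranyl-type bromide under non-acidic conditions that the acetal tolerates.

Step 6
Reactants: 8 furan-3-carbaldehyde; 9 propane-1,3-dithiol
Product: 10 2-(furan-3-yl)-1,3-dithiane
Conditions: BF3·OEt2 (cat.), CH2Cl2, 0 °C → rt
Reagents that add atoms: none
Why: Lewis-acid-catalysed dithioacetalisation should turn the aldehyde into its acyl-anion equivalent.

Step 7
Reactants: 10 2-(furan-3-yl)-1,3-dithiane; 7 2-[(4E,8E)-10-bromo-4,8-dimethyldeca-4,8-dien-1-yl]-1,3-dioxolane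
Product: 12 2-[(4E,8E)-10-[2-(furan-3-yl)-1,3-dithian-2-yl]-4,8-dimethyldeca-4,8-dien-1-yl]-1,3-dioxolane, via 2-(furan-3-yl)-2-lithio-1,3-dithiane 11 (not isolated)
Conditions: n-BuLi, THF, −40 °C; then 7, −78 → 0 °C
Reagents that add atoms: none
Why: In the Corey–Seebach alkylation the lithiated dithiane should displace the primary allylic bromide at the α-carbon (SN2), which attaches the masked furyl ketone carbon in the linear sense and leaves the (E)-alkene untouched.

Step 8
Reactants: 12 2-[(4E,8E)-10-[2-(furan-3-yl)-1,3-dithian-2-yl]-4,8-dimethyldeca-4,8-dien-1-yl]-1,3-dioxolane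
Product: 13 (5E,9E)-11-[2-(furan-3-yl)-1,3-dithian-2-yl]-5,9-dimethylundeca-5,9-dienal
Conditions: 2 M aq. HCl/THF (1:4), rt
Reagents that add atoms: water, O
Why: Acid-catalysed acetal hydrolysis should free the aldehyde while the dithiane, stable to aqueous acid, keeps the ketone masked.

Step 9
Reactants: 13 (5E,9E)-11-[2-(furan-3-yl)-1,3-dithian-2-yl]-5,9-dimethylundeca-5,9-dienal; 14 S-ethyl 2-(triphenyl-λ5-phosphanylidene)ethanethioate
Product: 15 S-ethyl (2E,7E,11E)-13-[2-(furan-3-yl)-1,3-dithian-2-yl]-7,11-dimethyltrideca-2,7,11-trienethioate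
Conditions: CH2Cl2, rt
Reagents that add atoms: none
Why: The Wittig olefination with a stabilised ylide should give the (E)-enethioate needed as conjugate acceptor.

Step 10
Reactants: 15 S-ethyl (2E,7E,11E)-13-[2-(furan-3-yl)-1,3-dithian-2-yl]-7,11-dimethyltrideca-2,7,11-trienethioate
Product: 16 S-ethyl (3S,7E,11E)-13-[2-(furan-3-yl)-1,3-dithian-2-yl]-3,7,11-trimethyltrideca-7,11-dienethioate
Conditions: MeMgBr (1.3 eq), CuBr·SMe2 (5 mol%), (S,RFe)-Josiphos (6 mol%), t-BuOMe, −75 °C
Reagents that add atoms: methylmagnesium bromide, C[Mg]Br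
Why: In the copper/Josiphos-catalysed asymmetric conjugate addition the chiral copper complex selects one face of the C2=C3 bond of the (E)-enethioate, so the new C3 centre is set (S) by catalyst control.

Step 11
Reactants: 16 S-ethyl (3S,7E,11E)-13-[2-(furan-3-yl)-1,3-dithian-2-yl]-3,7,11-trimethyltrideca-7,11-dienethioate
Product: 17 (3S,7E,11E)-13-[2-(furan-3-yl)-1,3-dithian-2-yl]-N-methoxy-N,3,7,11-tetramethyltrideca-7,11-dienamide
Conditions: MeNHOMe·HCl (2 eq), i-PrMgCl (4 eq), THF, −20 °C (amide premixed); then 16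
Reagents that add atoms: N,O-dimethylhydroxylamine hydrochloride, CNOC.Cl
Why: Aminolysis of the activated thioester by the preformed magnesium amide (Weinreb amide formation) should proceed without touching the β-stereocentre, which cannot epimerise.

Step 12
Reactants: 17 (3S,7E,11E)-13-[2-(furan-3-yl)-1,3-dithian-2-yl]-N-methoxy-N,3,7,11-tetramethyltrideca-7,11-dienamide
Product: 18 (6S,10E,14E)-16-[2-(furan-3-yl)-1,3-dithian-2-yl]-6,10,14-trimethylhexadeca-10,14-dien-2-yn-4-one
Conditions: 1-propynylmagnesium bromide (1.5 eq), THF, 0 °C; cold aq. NH4Cl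
Reagents that add atoms: 1-propynylmagnesium bromide, CC#C[Mg]Br
Why: In the Weinreb ketone synthesis the chelated tetrahedral intermediate should stop the addition at the ynone stage.

Step 13
Reactants: 18 (6S,10E,14E)-16-[2-(furan-3-yl)-1,3-dithian-2-yl]-6,10,14-trimethylhexadeca-10,14-dien-2-yn-4-one
Product: 19 (6S,10E,14E)-17-(furan-3-yl)-17,17-dimethoxy-6,10,14-trimethylheptadeca-10,14-dien-2-yn-4-one
Conditions: PhI(OCOCF3)2 (1.3 eq), MeOH, 0 °C, 10 min; Et3N quench; Et3N-deactivated silica
Reagents that add atoms: methanol, CO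
Why: Oxidative dethioacetalisation with a hypervalent iodine reagent in methanol should give the dimethyl ketal directly, because sulfur is oxidised far faster than the alkenes, furan or ynone; this replaces the gold-poisoning dithiane by a gold- and base-stable, acid-labile mask without ever freeing the base-sensitive β,γ-unsaturated ketone.

Step 14
Reactants: 19 (6S,10E,14E)-17-(furan-3-yl)-17,17-dimethoxy-6,10,14-trimethylheptadeca-10,14-dien-2-yn-4-one
Product: 21 tert-butyl (4E,6S,10E,14E)-17-(furan-3-yl)-17,17-dimethoxy-6,10,14-trimethylheptadeca-4,10,14-trien-2-yn-4-yl carbonate, via lithium (E)-enolate 20 (not isolated)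
Conditions: LiTMP (1.1 eq, from TMP/n-BuLi), THF, −78 °C; then Boc2O (1.3 eq), DMPU, −78 → −40 °C
Reagents that add atoms: di-tert-butyl dicarbonate, CC(C)(C)OC(=O)OC(=O)OC(C)(C)C
Why: Kinetic deprotonation by the hindered amide through a closed six-membered transition state (Ireland model) should place the C6 chain syn to the small, rod-like propynyl group and give the E(O)-enolate of the only enolisable position, which the hard electrophile Boc2O should trap on oxygen (enol carbonate formation) with retention of the geometry that becomes the (E)-alkylidene of the target.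

Step 15
Reactants: 21 tert-butyl (4E,6S,10E,14E)-17-(furan-3-yl)-17,17-dimethoxy-6,10,14-trimethylheptadeca-4,10,14-trien-2-yn-4-yl carbonate
Product: 24 (5E)-5-[(2S,6E,10E)-13-(furan-3-yl)-2,6,10-trimethyl-13-oxotrideca-6,10-dien-1-ylidene]-4-hydroxy-3-methylfuran-2(5H)-one, via bis(alkylidene)dioxolanone 22 (not isolated), via sodium tetronate dimethyl ketal 23 (not isolated)
Conditions: (i) Ph3PAuNTf2 (2 mol%), 2,6-di-tert-butylpyridine (5 mol%), CH2Cl2, 0 °C → rt; (ii) solvent switch, add to NaH (2.5 eq)/PhOH (0.2 eq), THF (0.01 M), 0 °C → rt; (iii) 1 M aq. HCl, THF, 0 °C, 30 min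
Reagents that add atoms: water, O
Why: Proposed new method: Cationic gold(I) activates the alkyne and the Boc carbonyl oxygen adds 5-exo-dig to the proximal alkyne carbon (anti-oxyauration), after which loss of isobutene and protodeauration give the temporary dioxolanone 22; this is the known gold-catalysed cyclisation of tert-butyl carbonates onto alkynes, here on an enol rather than a propargylic carbonate. Catalytic phenoxide then opens 22 reversibly to a sodium enolate that carries a phenyl carbonate on the neighbouring enol oxygen, and the enolate carbon derived from the ethylidene group attacks that carbonate carbon in a 5-(enolendo)-exo-trig Claisen closure that forms the C2–C3 bond and cleaves the temporary C2–O4 bond; NaH removes the acidic C3–H irreversibly, so 22 and both ring-opened regioisomers, which interconvert by O-acyl return, should all be funnelled to tetronate 23. The closest known reaction types are the intramolecular Claisen condensation of 4-oxohexanoate esters to 2-methylcyclopentane-1,3-dione (same enolendo geometry), the condensation of α-hydroxy ketones with dialkyl carbonates to tetronic acids, and the Steglich-type O-to-C carboxyl transfer of enol carbonates. No stereocentre is created: the (E)-alkylidene geometry is that of 21 and should persist because this C=C is at every stage an enol carbonate or an unprotonated enolate under aprotic conditions, and the methyl-bearing centre is not acidic in any intermediate. The step needs C-acylation at the methyl-bearing enolate carbon rather than at the alkylidene carbon that carries the branched chain; the much smaller steric demand of the former, the equilibration of both enolates through 22 and high dilution should secure this, while the ketal keeps the furyl ketone from enolising. The acidic work-up protonates the tetronate and hydrolyses the ketal to the β,γ-unsaturated ketone under conditions too mild for conjugation.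

## Compound list

1 | geranyl acetate | CC(C)=CCC/C(C)=C/COC(C)=O | starting material
2 | (2E,6E)-8-hydroxy-3,7-dimethylocta-2,6-dien-1-yl acetate | OC/C(C)=C/CC/C(C)=C/COC(C)=O | intermediate
3 | (2E,6E)-8-bromo-3,7-dimethylocta-2,6-dien-1-yl acetate | BrC/C(C)=C/CC/C(C)=C/COC(C)=O | intermediate
4 | [2-(1,3-dioxolan-2-yl)ethyl]magnesium bromide | Br[Mg]CCC1OCCO1 | starting material
5 | (2E,6E)-10-(1,3-dioxolan-2-yl)-3,7-dimethyldeca-2,6-dien-1-yl acetate | C1COC(CCC/C(C)=C/CC/C(C)=C/COC(C)=O)O1 | intermediate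
6 | (2E,6E)-10-(1,3-dioxolan-2-yl)-3,7-dimethyldeca-2,6-dien-1-ol | C1COC(CCC/C(C)=C/CC/C(C)=C/CO)O1 | intermediate
7 | 2-[(4E,8E)-10-bromo-4,8-dimethyldeca-4,8-dien-1-yl]-1,3-dioxolane | C1COC(CCC/C(C)=C/CC/C(C)=C/CBr)O1 | intermediate
8 | furan-3-carbaldehyde | O=Cc1ccoc1 | starting material
9 | propane-1,3-dithiol | SCCCS | starting material
10 | 2-(furan-3-yl)-1,3-dithiane | C1CSC(SC1)c1ccoc1 | intermediate
11 | 2-(furan-3-yl)-2-lithio-1,3-dithiane | [Li]C1(SCCCS1)c1ccoc1 | intermediate
12 | 2-[(4E,8E)-10-[2-(furan-3-yl)-1,3-dithian-2-yl]-4,8-dimethyldeca-4,8-dien-1-yl]-1,3-dioxolane | C1COC(CCC/C(C)=C/CC/C(C)=C/CC2(SCCCS2)c2ccoc2)O1 | intermediate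
13 | (5E,9E)-11-[2-(furan-3-yl)-1,3-dithian-2-yl]-5,9-dimethylundeca-5,9-dienal | O=CCCC/C(C)=C/CC/C(C)=C/CC1(SCCCS1)c1ccoc1 | intermediate
14 | S-ethyl 2-(triphenyl-λ5-phosphanylidene)ethanethioate | CCSC(=O)C=P(c1ccccc1)(c1ccccc1)c1ccccc1 | starting material
15 | S-ethyl (2E,7E,11E)-13-[2-(furan-3-yl)-1,3-dithian-2-yl]-7,11-dimethyltrideca-2,7,11-trienethioate | CCSC(=O)/C=C/CCC/C(C)=C/CC/C(C)=C/CC1(SCCCS1)c1ccoc1 | intermediate
16 | S-ethyl (3S,7E,11E)-13-[2-(furan-3-yl)-1,3-dithian-2-yl]-3,7,11-trimethyltrideca-7,11-dienethioate | CCSC(=O)C[C@@H](C)CCC/C(C)=C/CC/C(C)=C/CC1(SCCCS1)c1ccoc1 | intermediate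
17 | (3S,7E,11E)-13-[2-(furan-3-yl)-1,3-dithian-2-yl]-N-methoxy-N,3,7,11-tetramethyltrideca-7,11-dienamide | CON(C)C(=O)C[C@@H](C)CCC/C(C)=C/CC/C(C)=C/CC1(SCCCS1)c1ccoc1 | intermediate
18 | (6S,10E,14E)-16-[2-(furan-3-yl)-1,3-dithian-2-yl]-6,10,14-trimethylhexadeca-10,14-dien-2-yn-4-one | CC#CC(=O)C[C@@H](C)CCC/C(C)=C/CC/C(C)=C/CC1(SCCCS1)c1ccoc1 | intermediate
19 | (6S,10E,14E)-17-(furan-3-yl)-17,17-dimethoxy-6,10,14-trimethylheptadeca-10,14-dien-2-yn-4-one | CC#CC(=O)C[C@@H](C)CCC/C(C)=C/CC/C(C)=C/CC(OC)(OC)c1ccoc1 | intermediate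
20 | lithium (4E,6S,10E,14E)-17-(furan-3-yl)-17,17-dimethoxy-6,10,14-trimethylheptadeca-4,10,14-trien-2-yn-4-olate | CC#C/C(O[Li])=C\[C@@H](C)CCC/C(C)=C/CC/C(C)=C/CC(OC)(OC)c1ccoc1 | intermediate
21 | tert-butyl (4E,6S,10E,14E)-17-(furan-3-yl)-17,17-dimethoxy-6,10,14-trimethylheptadeca-4,10,14-trien-2-yn-4-yl carbonate | CC#C/C(OC(=O)OC(C)(C)C)=C\[C@@H](C)CCC/C(C)=C/CC/C(C)=C/CC(OC)(OC)c1ccoc1 | intermediate
22 | (4Z,5E)-4-ethylidene-5-[(2S,6E,10E)-13-(furan-3-yl)-13,13-dimethoxy-2,6,10-trimethyltrideca-6,10-dien-1-ylidene]-1,3-dioxolan-2-one | C/C=C1\OC(=O)O\C1=C\[C@@H](C)CCC/C(C)=C/CC/C(C)=C/CC(OC)(OC)c1ccoc1 | intermediate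
23 | sodium (5E)-5-[(2S,6E,10E)-13-(furan-3-yl)-13,13-dimethoxy-2,6,10-trimethyltrideca-6,10-dien-1-ylidene]-3-methyl-2-oxo-2,5-dihydrofuran-4-olate | [Na+].CC1=C([O-])/C(=C\[C@@H](C)CCC/C(C)=C/CC/C(C)=C/CC(OC)(OC)c2ccoc2)OC1=O | intermediate
24 | (5E)-5-[(2S,6E,10E)-13-(furan-3-yl)-2,6,10-trimethyl-13-oxotrideca-6,10-dien-1-ylidene]-4-hydroxy-3-methylfuran-2(5H)-one | CC1=C(O)/C(=C\[C@@H](C)CCC/C(C)=C/CC/C(C)=C/CC(=O)c2ccoc2)OC1=O | target

## Step count and risks

Total step count: 15. Longest linear sequence: 14 (steps 1–5 and 7–15 from geranyl acetate; step 6 is a one-step side branch).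

Steps most likely to fail:

1. Step 15 (Proposed new method). The C-acylation has to pass through a strained enolendo transition state. It may be outrun by carbonate transfer between ring-opened enolates (oligomerisation), by acylation at the chain-bearing enolate carbon, or the gold stage may close 6-endo. The fallback uses known chemistry, buys the butenolide ring and makes the alkylidene by aldol addition and anti-elimination; it sets out from aldehyde 13 and comes back at target 24. Wittig methylenation of 13 (Ph3P=CH2, THF) should give 2-(furan-3-yl)-2-[(2E,6E)-3,7-dimethyldodeca-2,6,11-trien-1-yl]-1,3-dithiane F1. Zirconium-catalysed asymmetric carboalumination of the terminal alkene (ZACA: Me3Al, (+)-(NMI)2ZrCl2 cat., then O2; catalyst enantiomer chosen for the (S)-alcohol) should give (2S,6E,10E)-12-[2-(furan-3-yl)-1,3-dithian-2-yl]-2,6,10-trimethyldodeca-6,10-dien-1-ol F2. Parikh–Doering oxidation, which spares the dithiane and the α-centre, should give (2S,6E,10E)-12-[2-(furan-3-yl)-1,3-dithian-2-yl]-2,6,10-trimethyldodeca-6,10-dienal F3. Aldol addition of the C5-lithio derivative of 4-methoxy-3-methylfuran-2(5H)-one (LDA, THF, −78 °C) should give 5-[(2S,6E,10E)-12-[2-(furan-3-yl)-1,3-dithian-2-yl]-1-hydroxy-2,6,10-trimethyldodeca-6,10-dien-1-yl]-4-methoxy-3-methylfuran-2(5H)-one F4 as a diastereomer mixture. The pair with like configuration at C5 and the carbinol carbon (5R*,1′R*) is separated; in it the anti-periplanar H–C5/C–O arrangement places the chain next to C4. Mitsunobu-type anti-dehydration (DEAD, PPh3) of that pair should give (5E)-5-[(2S,6E,10E)-12-[2-(furan-3-yl)-1,3-dithian-2-yl]-2,6,10-trimethyldodeca-6,10-dien-1-ylidene]-4-methoxy-3-methylfuran-2(5H)-one F5. Alkylative dithiane hydrolysis (MeI, CaCO3, aq. MeCN) should give (5E)-5-[(2S,6E,10E)-13-(furan-3-yl)-2,6,10-trimethyl-13-oxotrideca-6,10-dien-1-ylidene]-4-methoxy-3-methylfuran-2(5H)-one F6, and O-demethylation with LiCl in DMF followed by acidification should return 24.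

2. Step 14. E(O) control may be lost through proton exchange between enolate and unreacted ketone, the lithium enolate may be acylated on carbon by Boc2O, or the propargylic methyl may be deprotonated instead. The fallback relays the enolate through a silyl enol ether whose geometry can be checked and upgraded before the carbonate is installed; it sets out from 19 and comes back at 21. Deprotonation with LiTMP in the presence of Me3SiCl (in-situ quench, THF, −78 °C) should give [(4E,6S,10E,14E)-17-(furan-3-yl)-17,17-dimethoxy-6,10,14-trimethylheptadeca-4,10,14-trien-2-yn-4-yl]oxy(trimethyl)silane F7. After purification, MeLi (THF, −20 °C) regenerates the amine-free lithium enolate 20 with retention of geometry, and Boc2O/DMPU then gives 21.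

3. Step 13. The hypervalent iodine reagent may attack the electron-rich furan, or acid-promoted addition of methanol to the ynone may compete with sulfur oxidation. The fallback changes the mask one stage earlier by a non-oxidative route; it sets out from Weinreb amide 17 and comes back at 19. Alkylative hydrolysis of the dithiane (MeI, CaCO3, aq. MeCN) should give (3S,7E,11E)-13-(furan-3-yl)-N-methoxy-N,3,7,11-tetramethyl-13-oxotrideca-7,11-dienamide F8 without base. Silyl-triflate-catalysed ketalisation (MeOSiMe3, TMSOTf cat., CH2Cl2, −78 °C), which does not move β,γ-double bonds, should give (3S,7E,11E)-13-(furan-3-yl)-N,13,13-trimethoxy-N,3,7,11-tetramethyltrideca-7,11-dienamide F9. Addition of 1-propynylmagnesium bromide (THF, 0 °C, buffered work-up) then gives 19.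

## Further compounds

F1 | step 15 | 2-(furan-3-yl)-2-[(2E,6E)-3,7-dimethyldodeca-2,6,11-trien-1-yl]-1,3-dithiane | C=CCCC/C(C)=C/CC/C(C)=C/CC1(SCCCS1)c1ccoc1
F2 | step 15 | (2S,6E,10E)-12-[2-(furan-3-yl)-1,3-dithian-2-yl]-2,6,10-trimethyldodeca-6,10-dien-1-ol | OC[C@@H](C)CCC/C(C)=C/CC/C(C)=C/CC1(SCCCS1)c1ccoc1
F3 | step 15 | (2S,6E,10E)-12-[2-(furan-3-yl)-1,3-dithian-2-yl]-2,6,10-trimethyldodeca-6,10-dienal | O=C[C@@H](C)CCC/C(C)=C/CC/C(C)=C/CC1(SCCCS1)c1ccoc1
F4 | step 15 | 5-[(2S,6E,10E)-12-[2-(furan-3-yl)-1,3-dithian-2-yl]-1-hydroxy-2,6,10-trimethyldodeca-6,10-dien-1-yl]-4-methoxy-3-methylfuran-2(5H)-one (diastereomers at C5 and C1′) | COC1=C(C)C(=O)OC1C(O)[C@@H](C)CCC/C(C)=C/CC/C(C)=C/CC1(SCCCS1)c1ccoc1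
F5 | step 15 | (5E)-5-[(2S,6E,10E)-12-[2-(furan-3-yl)-1,3-dithian-2-yl]-2,6,10-trimethyldodeca-6,10-dien-1-ylidene]-4-methoxy-3-methylfuran-2(5H)-one | CC1=C(OC)/C(=C\[C@@H](C)CCC/C(C)=C/CC/C(C)=C/CC2(SCCCS2)c2ccoc2)OC1=O
F6 | step 15 | (5E)-5-[(2S,6E,10E)-13-(furan-3-yl)-2,6,10-trimethyl-13-oxotrideca-6,10-dien-1-ylidene]-4-methoxy-3-methylfuran-2(5H)-one | CC1=C(OC)/C(=C\[C@@H](C)CCC/C(C)=C/CC/C(C)=C/CC(=O)c2ccoc2)OC1=O
F7 | step 14 | [(4E,6S,10E,14E)-17-(furan-3-yl)-17,17-dimethoxy-6,10,14-trimethylheptadeca-4,10,14-trien-2-yn-4-yl]oxy(trimethyl)silane | CC#C/C(O[Si](C)(C)C)=C\[C@@H](C)CCC/C(C)=C/CC/C(C)=C/CC(OC)(OC)c1ccoc1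
F8 | step 13 | (3S,7E,11E)-13-(furan-3-yl)-N-methoxy-N,3,7,11-tetramethyl-13-oxotrideca-7,11-dienamide | CON(C)C(=O)C[C@@H](C)CCC/C(C)=C/CC/C(C)=C/CC(=O)c1ccoc1
F9 | step 13 | (3S,7E,11E)-13-(furan-3-yl)-N,13,13-trimethoxy-N,3,7,11-tetramethyltrideca-7,11-dienamide | CON(C)C(=O)C[C@@H](C)CCC/C(C)=C/CC/C(C)=C/CC(OC)(OC)c1ccoc1
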